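**Strategy.** Everything rests on cutting the dihydrofuran ring (O1–C2–C3–C3a–C7a) away from its arene. The arene carbon C7a lies between the C7 methoxy group and the only free ortho C–H (C3a), so an aryl iodide iodinated at C7a is annulated with an enantiopure cis-epoxide by palladium/norbornene relay catalysis. One operation makes C3a–C3 (ortho C–H alkylation with inversion at the epoxide carbon) and O1–C7a (ipso C–O coupling), turning the cis-epoxide into the trans-2-aryl-3-(oxymethyl) ring. The precursors are the complete (3R,4R)-dibenzylbutyrolactone carrying a 4-iodo-3-methoxybenzyl group and a cis-3-aryl glycidyl benzyl ether whose aryl group is mesylate-deactivated.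

Key step: step 11

Remark: the new ring is numbered as a 2,3-dihydro-1-benzofuran (O1, C2, C3, C3a, C4 to C7, C7a); the facial sense of the epoxidation in step 10 is assigned by analogy with the behaviour of the same catalyst towards cis-β-methylstyrene and cis-cinnamate esters, and compounds 1, 3, 4, 11, 15 and 17 are taken as catalogue chemicals.

**Route**

Step 1
Reactants: 1 (4-iodo-3-methoxyphenyl)methanol
Product: 2 4-(bromomethyl)-1-iodo-2-methoxybenzene
Conditions: PBr3 (0.4 equiv), CH2Cl2, 0 °C to rt
Reagents that add atoms: phosphorus tribromide, BrP(Br)Br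
Why: bromination of a primary benzylic alcohol through its phosphite ester (SN2 by bromide), with the aryl iodide and methyl ether inert.

Step 2
Reactants: 3 (4R)-4-benzyl-1,3-oxazolidin-2-one; 4 4-tert-butoxy-4-oxobutanoic acid
Product: 6 tert-butyl 4-[(4R)-4-benzyl-2-oxo-1,3-oxazolidin-3-yl]-4-oxobutanoate, via mixed pivalic anhydride 5 (not isolated)
Conditions: 4, t-BuCOCl, Et3N, THF, −20 °C; then 3, LiCl, −20 °C to rt
Reagents that add atoms: none
Why: N-acylation of the oxazolidinone by a mixed anhydride (LiCl/Et3N protocol) should occur at the unhindered succinyl carbonyl and leave the tert-butyl ester untouched.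

Step 3
Reactants: 6 tert-butyl 4-[(4R)-4-benzyl-2-oxo-1,3-oxazolidin-3-yl]-4-oxobutanoate; 2 4-(bromomethyl)-1-iodo-2-methoxybenzene
Product: 8 tert-butyl (3R)-4-[(4R)-4-benzyl-2-oxo-1,3-oxazolidin-3-yl]-3-[(4-iodo-3-methoxyphenyl)methyl]-4-oxobutanoate, via sodium enolate 7 (not isolated)
Conditions: NaN(SiMe3)2, THF, −78 °C; then 2, −78 to −40 °C
Reagents that add atoms: none
Why: Evans asymmetric alkylation, in which only the imide is enolised (far more acidic than the tert-butyl ester) and the chelated Z enolate is benzylated on the face away from the benzyl group of the (R) auxiliary, setting the (R) centre that becomes C4 of the lactone.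

Step 4
Reactants: 8 tert-butyl (3R)-4-[(4R)-4-benzyl-2-oxo-1,3-oxazolidin-3-yl]-3-[(4-iodo-3-methoxyphenyl)methyl]-4-oxobutanoate
Product: 10 (4R)-4-[(4-iodo-3-methoxyphenyl)methyl]oxolan-2-one, via hydroxy tert-butyl ester 9 (not isolated)
Conditions: LiBH4, MeOH (1 equiv), THF, 0 °C; then CF3CO2H, CH2Cl2, rt
Reagents that add atoms: none
Why: reductive removal of the auxiliary (the imide carbonyl is reduced in preference to the tert-butyl ester, the aryl iodide is untouched) followed by acid-promoted lactonisation with loss of isobutene, neither of which involves the stereocentre.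

Step 5
Reactants: 11 [4-(benzyloxy)-3-methoxyphenyl]methanol
Product: 12 1-(benzyloxy)-4-(bromomethyl)-2-methoxybenzene
Conditions: PBr3 (0.4 equiv), CH2Cl2, 0 °C
Reagents that add atoms: phosphorus tribromide, BrP(Br)Br
Why: the same benzylic alcohol to bromide conversion as in step 1, with the aryl benzyl ether stable at 0 °C.

Step 6
Reactants: 10 (4R)-4-[(4-iodo-3-methoxyphenyl)methyl]oxolan-2-one; 12 1-(benzyloxy)-4-(bromomethyl)-2-methoxybenzene
Product: 14 (3R,4R)-3-{[4-(benzyloxy)-3-methoxyphenyl]methyl}-4-[(4-iodo-3-methoxyphenyl)methyl]oxolan-2-one, via lithium enolate 13 (not isolated)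
Conditions: LiN(SiMe3)2, THF, −78 °C; then 12, −78 to −30 °C
Reagents that add atoms: none
Why: alkylation of the lactone enolate should occur anti to the C4 substituent (substrate control), giving the trans (3R,4R) lactone, which is also the thermodynamic isomer, while the silylamide base leaves the aryl iodide alone.

Step 7
Reactants: 15 4-bromo-2-methoxyphenol
Product: 16 4-bromo-2-methoxyphenyl methanesulfonate
Conditions: MeSO2Cl, Et3N, CH2Cl2, 0 °C
Reagents that add atoms: methanesulfonyl chloride, CS(=O)(=O)Cl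
Why: O-sulfonylation of the phenol, the mesylate being chosen because it is stable to base and to palladium with the ligands used and because it makes the aryl ring electron-poor for steps 10 and 11.

Step 8
Reactants: 16 4-bromo-2-methoxyphenyl methanesulfonate; 17 benzyl prop-2-yn-1-yl ether
Product: 18 4-[3-(benzyloxy)prop-1-yn-1-yl]-2-methoxyphenyl methanesulfonate
Conditions: PdCl2(PPh3)2 (3 mol %), CuI (copper iodide, 5 mol %), Et3N, DMF, 70 °C
Reagents that add atoms: none
Why: Sonogashira coupling at the aryl bromide, which is activated by the para sulfonyloxy group, while the aryl mesylate does not undergo oxidative addition with PPh3 as ligand.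

Step 9
Reactants: 18 4-[3-(benzyloxy)prop-1-yn-1-yl]-2-methoxyphenyl methanesulfonate
Product: 19 4-[(1Z)-3-(benzyloxy)prop-1-en-1-yl]-2-methoxyphenyl methanesulfonate
Conditions: H2 (1 atm), Lindlar catalyst (Pd on CaCO3 poisoned with Pb(OAc)2), quinoline, EtOAc, rt
Reagents that add atoms: none
Why: Lindlar semihydrogenation adds H2 syn to the alkyne and should stop at the Z alkene, the benzyl ether and aryl sulfonate being stable on the poisoned catalyst.

Step 10
Reactants: 19 4-[(1Z)-3-(benzyloxy)prop-1-en-1-yl]-2-methoxyphenyl methanesulfonate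
Product: 20 4-{(2R,3S)-3-[(benzyloxy)methyl]oxiran-2-yl}-2-methoxyphenyl methanesulfonate (cis-epoxide)
Conditions: (R,R)-Mn(salen)Cl (5 mol %; salen = N,N'-bis(3,5-di-tert-butylsalicylidene)cyclohexane-1,2-diamine dianion), 4-phenylpyridine N-oxide (20 mol %), aq NaOCl (pH 11.3), CH2Cl2, 0 °C
Reagents that add atoms: sodium hypochlorite, [Na+].[O-]Cl
Why: Jacobsen–Katsuki epoxidation of a cis-disubstituted aryl-conjugated alkene, in which side-on approach to the oxo-manganese species of the (R,R) catalyst should make the benzylic carbon (R) and hence give the cis (2R,3S) epoxide, with the N-oxide additive and the electron-poor aryl group limiting leakage to the trans-epoxide.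

Step 11
Reactants: 14 (3R,4R)-3-{[4-(benzyloxy)-3-methoxyphenyl]methyl}-4-[(4-iodo-3-methoxyphenyl)methyl]oxolan-2-one; 20 4-{(2R,3S)-3-[(benzyloxy)methyl]oxiran-2-yl}-2-methoxyphenyl methanesulfonate
Product: 21 (3R,4R)-3-{[4-(benzyloxy)-3-methoxyphenyl]methyl}-4-({(2S,3R)-3-[(benzyloxy)methyl]-7-methoxy-2-[3-methoxy-4-(methanesulfonyloxy)phenyl]-2,3-dihydro-1-benzofuran-5-yl}methyl)oxolan-2-one
Conditions: Pd(OAc)2 (10 mol %), XPhos (20 mol %), potassium 5-norbornene-2-carboxylate (50 mol %), K2CO3 (2 equiv), 20 (1.5 equiv), NMP, 90 °C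
Reagents that add atoms: none
Why: Proposed new method: oxidative addition of 14 to zerovalent palladium, norbornene insertion and ortho C–H palladation at C3a give an aryl-norbornyl palladacycle of divalent palladium, which is expected to open epoxide 20 by SN2-type oxidative addition at the CH(CH2OBn) carbon (anti to its C–O bond) to give tetravalent palladium; aryl–alkyl reductive elimination then forms C3a–C3, norbornene is extruded, and the resulting aryl-palladium alkoxide forms O1–C7a. The closest known reaction type is the palladium/norbornene (Catellani-type) annulation of aryl iodides with terminal epoxides to 2,3-dihydrobenzofurans, together with the inversion seen when secondary alkyl iodides are used in Catellani alkylations; the 2,3-disubstituted cis-epoxide is the new element. The dihydrofuran ring is closed by C(aryl)–O reductive elimination from a six-membered oxapalladacycle, which gives the five-membered ring. C3 is set by stereospecific inversion of the (S) epoxide carbon and C2 is carried over unchanged from the Jacobsen epoxide, so the cis-epoxide maps onto the trans (2S,3R) ring. The step needs attack at the non-benzylic epoxide carbon: the mesylate makes the aryl group electron-poor and so removes the usual benzylic bias of epoxide opening, the bulky palladacycle should prefer the carbon carrying the smaller CH2OBn group, and the basic medium suppresses acid-type rearrangement of the epoxide. Mono-functionalisation is secured by the C7 methoxy group, which blocks the second ortho position and promotes norbornene extrusion.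

Step 12
Reactants: 21 (mesylate-protected annulation product)
Product: 23 (3R,4R)-3-{[4-(benzyloxy)-3-methoxyphenyl]methyl}-4-({(2S,3R)-3-[(benzyloxy)methyl]-2-(4-hydroxy-3-methoxyphenyl)-7-methoxy-2,3-dihydro-1-benzofuran-5-yl}methyl)oxolan-2-one, via ring-opened dipotassium salt 22 (not isolated)
Conditions: KOH, MeOH/THF/H2O, 50 °C (argon); then 1 M HCl, rt
Reagents that add atoms: none
Why: hydroxide cleaves the aryl mesylate at sulfur while the lactone opens reversibly to the hydroxy carboxylate, and acidification re-closes the γ-lactone, with no stereocentre affected because the carboxylate α-carbon is not deprotonated and the trans lactone is the thermodynamic isomer.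

Step 13
Reactants: 23 (dibenzyl ether of the target)
Product: 24 lappaol A, (3R,4R)-3-[(4-hydroxy-3-methoxyphenyl)methyl]-4-{[(2S,3R)-2-(4-hydroxy-3-methoxyphenyl)-3-(hydroxymethyl)-7-methoxy-2,3-dihydro-1-benzofuran-5-yl]methyl}oxolan-2-one
Conditions: H2 (1 atm), Pd/C (10 % palladium on carbon), EtOAc/MeOH, rt
Reagents that add atoms: none
Why: hydrogenolysis of the aryl benzyl ether and the primary alkyl benzyl ether, under mild neutral conditions in which the ring C2–O1 bond is expected to be cleaved far more slowly than the O-benzyl groups.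

**Compound list**

1 | (4-iodo-3-methoxyphenyl)methanol | COc1cc(CO)ccc1I | starting material
2 | 4-(bromomethyl)-1-iodo-2-methoxybenzene | COc1cc(CBr)ccc1I | intermediate
3 | (4R)-4-benzyl-1,3-oxazolidin-2-one | O=C1N[C@H](Cc2ccccc2)CO1 | starting material
4 | 4-tert-butoxy-4-oxobutanoic acid | CC(C)(C)OC(=O)CCC(=O)O | starting material
5 | 4-tert-butoxy-4-oxobutanoic pivalic anhydride (mixed anhydride) | CC(C)(C)OC(=O)CCC(=O)OC(=O)C(C)(C)C | intermediate
6 | tert-butyl 4-[(4R)-4-benzyl-2-oxo-1,3-oxazolidin-3-yl]-4-oxobutanoate | CC(C)(C)OC(=O)CCC(=O)N1[C@H](Cc2ccccc2)COC1=O | intermediate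
7 | sodium (Z)-enolate of imide 6 | CC(C)(C)OC(=O)C/C=C(\[O-])N1[C@H](Cc2ccccc2)COC1=O.[Na+] | intermediate
8 | tert-butyl (3R)-4-[(4R)-4-benzyl-2-oxo-1,3-oxazolidin-3-yl]-3-[(4-iodo-3-methoxyphenyl)methyl]-4-oxobutanoate | CC(C)(C)OC(=O)C[C@@H](Cc1ccc(I)c(OC)c1)C(=O)N1[C@H](Cc2ccccc2)COC1=O | intermediate
9 | tert-butyl (3R)-4-hydroxy-3-[(4-iodo-3-methoxyphenyl)methyl]butanoate | CC(C)(C)OC(=O)C[C@@H](Cc1ccc(I)c(OC)c1)CO | intermediate
10 | (4R)-4-[(4-iodo-3-methoxyphenyl)methyl]oxolan-2-one | O=C1C[C@@H](Cc2ccc(I)c(OC)c2)CO1 | intermediate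
11 | [4-(benzyloxy)-3-methoxyphenyl]methanol | COc1cc(CO)ccc1OCc1ccccc1 | starting material
12 | 1-(benzyloxy)-4-(bromomethyl)-2-methoxybenzene | COc1cc(CBr)ccc1OCc1ccccc1 | intermediate
13 | lithium enolate of lactone 10 | [Li+].[O-]C1=C[C@@H](Cc2ccc(I)c(OC)c2)CO1 | intermediate
14 | (3R,4R)-3-{[4-(benzyloxy)-3-methoxyphenyl]methyl}-4-[(4-iodo-3-methoxyphenyl)methyl]oxolan-2-one | COc1cc(C[C@H]2C(=O)OC[C@@H]2Cc2ccc(I)c(OC)c2)ccc1OCc1ccccc1 | intermediate
15 | 4-bromo-2-methoxyphenol | COc1cc(Br)ccc1O | starting material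
16 | 4-bromo-2-methoxyphenyl methanesulfonate | COc1cc(Br)ccc1OS(C)(=O)=O | intermediate
17 | benzyl prop-2-yn-1-yl ether | C#CCOCc1ccccc1 | starting material
18 | 4-[3-(benzyloxy)prop-1-yn-1-yl]-2-methoxyphenyl methanesulfonate | COc1cc(C#CCOCc2ccccc2)ccc1OS(C)(=O)=O | intermediate
19 | 4-[(1Z)-3-(benzyloxy)prop-1-en-1-yl]-2-methoxyphenyl methanesulfonate | COc1cc(/C=C\COCc2ccccc2)ccc1OS(C)(=O)=O | intermediate
20 | 4-{(2R,3S)-3-[(benzyloxy)methyl]oxiran-2-yl}-2-methoxyphenyl methanesulfonate | COc1cc([C@H]2O[C@H]2COCc2ccccc2)ccc1OS(C)(=O)=O | intermediate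
21 | (3R,4R)-3-{[4-(benzyloxy)-3-methoxyphenyl]methyl}-4-({(2S,3R)-3-[(benzyloxy)methyl]-7-methoxy-2-[3-methoxy-4-(methanesulfonyloxy)phenyl]-2,3-dihydro-1-benzofuran-5-yl}methyl)oxolan-2-one | COc1cc(C[C@H]2C(=O)OC[C@@H]2Cc2cc(OC)c3c(c2)[C@H](COCc2ccccc2)[C@@H](c2ccc(OS(C)(=O)=O)c(OC)c2)O3)ccc1OCc1ccccc1 | intermediate
22 | dipotassium salt of the ring-opened hydroxy acid phenolate derived from 21 | COc1cc(C[C@@H](C(=O)[O-])[C@H](CO)Cc2cc(OC)c3c(c2)[C@H](COCc2ccccc2)[C@@H](c2ccc([O-])c(OC)c2)O3)ccc1OCc1ccccc1.[K+].[K+] | intermediate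
23 | (3R,4R)-3-{[4-(benzyloxy)-3-methoxyphenyl]methyl}-4-({(2S,3R)-3-[(benzyloxy)methyl]-2-(4-hydroxy-3-methoxyphenyl)-7-methoxy-2,3-dihydro-1-benzofuran-5-yl}methyl)oxolan-2-one | COc1cc(C[C@H]2C(=O)OC[C@@H]2Cc2cc(OC)c3c(c2)[C@H](COCc2ccccc2)[C@@H](c2ccc(O)c(OC)c2)O3)ccc1OCc1ccccc1 | intermediate
24 | lappaol A | COc1cc(C[C@H]2C(=O)OC[C@@H]2Cc2cc(OC)c3c(c2)[C@H](CO)[C@@H](c2ccc(O)c(OC)c2)O3)ccc1O | target

**Step count.** Total: 13 steps. Longest linear sequence: 7 steps (steps 2, 3, 4, 6, 11, 12, 13; the epoxide branch, steps 7 to 13, is equally long).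

**Steps most likely to fail**

Step 11 (Proposed new method). The internal epoxide may fail to add oxidatively to the palladacycle, so that ipso reduction or homocoupling of the aryl iodide takes over. It may also be opened at the benzylic carbon, or lose stereospecificity through iodide-mediated double inversion. The fallback uses known chemistry, sets out from 14 and returns at 24. Miyaura borylation of 14 (B2pin2, PdCl2(dppf), KOAc, dioxane, 80 °C) should give the pinacol boronate F1, which is oxidised (NaBO3·4H2O, THF/H2O, rt) to the phenol F2. Oxidative β-5 cross-coupling of F2 with commercial (E)-coniferyl alcohol (Ag2O, acetone/CH2Cl2, rt) should then give the trans-phenylcoumaran, benzyl-protected lappaol A F3. Its (2R,3S) ring diastereomer would form alongside and would have to be removed by preparative HPLC. Hydrogenolysis under the conditions of step 13 gives 24. This fallback gives up the stereospecific annulation: the ring is trans, but its absolute configuration is not controlled.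

Step 10. Collapse of the radical intermediate with C–C rotation may leak trans-epoxide, and the enantioselectivity on this ether-substituted cis-alkene may fall short. The fallback sets out from 16 and returns at 20. Sonogashira coupling of 16 with propargyl alcohol (PdCl2(PPh3)2, CuI, Et3N, 70 °C) gives the arylpropargyl alcohol F4, and Lindlar semihydrogenation gives the (Z)-allylic alcohol F5. Hydroxyl-directed Sharpless asymmetric epoxidation (Ti(OiPr)4, L-(+)-diisopropyl tartrate, t-BuOOH, 4 Å molecular sieves, CH2Cl2, −20 °C) should give the cis-epoxy alcohol F6. Benzylation under non-basic conditions (BnBr, Ag2O, CH2Cl2), which avoids Payne rearrangement, then gives 20.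

Step 13. Over-reduction may occur by hydrogenolytic cleavage of the ring C2–O1 bond, which is benzylic and activated by the free para-hydroxyl group. The fallback sets out from 21 and returns at 24 by reversing the last two operations. Compound 21 is hydrogenolysed (H2, Pd/C, EtOAc) while the C2 aryl ring is still deactivated by the mesylate, giving O-mesyl lappaol A F7. Hydroxide cleavage of the mesylate (KOH, MeOH/H2O, 50 °C) passes through the ring-opened tripotassium salt F8, and acidification as in step 12 gives 24.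

Further compounds
F1 | step 11 | (3R,4R)-3-{[4-(benzyloxy)-3-methoxyphenyl]methyl}-4-{[3-methoxy-4-(4,4,5,5-tetramethyl-1,3,2-dioxaborolan-2-yl)phenyl]methyl}oxolan-2-one | COc1cc(C[C@H]2C(=O)OC[C@@H]2Cc2ccc(B3OC(C)(C)C(C)(C)O3)c(OC)c2)ccc1OCc1ccccc1
F2 | step 11 | (3R,4R)-3-{[4-(benzyloxy)-3-methoxyphenyl]methyl}-4-[(4-hydroxy-3-methoxyphenyl)methyl]oxolan-2-one | COc1cc(C[C@H]2C(=O)OC[C@@H]2Cc2ccc(O)c(OC)c2)ccc1OCc1ccccc1
F3 | step 11 | (3R,4R)-3-{[4-(benzyloxy)-3-methoxyphenyl]methyl}-4-{[(2S,3R)-2-(4-hydroxy-3-methoxyphenyl)-3-(hydroxymethyl)-7-methoxy-2,3-dihydro-1-benzofuran-5-yl]methyl}oxolan-2-one | COc1cc(C[C@H]2C(=O)OC[C@@H]2Cc2cc(OC)c3c(c2)[C@H](CO)[C@@H](c2ccc(O)c(OC)c2)O3)ccc1OCc1ccccc1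
F4 | step 10 | 4-(3-hydroxyprop-1-yn-1-yl)-2-methoxyphenyl methanesulfonate | COc1cc(C#CCO)ccc1OS(C)(=O)=O
F5 | step 10 | 4-[(1Z)-3-hydroxyprop-1-en-1-yl]-2-methoxyphenyl methanesulfonate | COc1cc(/C=C\CO)ccc1OS(C)(=O)=O
F6 | step 10 | 4-[(2R,3S)-3-(hydroxymethyl)oxiran-2-yl]-2-methoxyphenyl methanesulfonate | COc1cc([C@H]2O[C@H]2CO)ccc1OS(C)(=O)=O
F7 | step 13 | 4-[(2S,3R)-5-{[(3R,4R)-4-[(4-hydroxy-3-methoxyphenyl)methyl]-5-oxooxolan-3-yl]methyl}-3-(hydroxymethyl)-7-methoxy-2,3-dihydro-1-benzofuran-2-yl]-2-methoxyphenyl methanesulfonate | COc1cc(C[C@H]2C(=O)OC[C@@H]2Cc2cc(OC)c3c(c2)[C@H](CO)[C@@H](c2ccc(OS(C)(=O)=O)c(OC)c2)O3)ccc1O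
F8 | step 13 | tripotassium salt of the ring-opened hydroxy acid bis-phenolate of lappaol A | COc1cc(C[C@@H](C(=O)[O-])[C@H](CO)Cc2cc(OC)c3c(c2)[C@H](CO)[C@@H](c2ccc([O-])c(OC)c2)O3)ccc1[O-].[K+].[K+].[K+]
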